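## Structural features

Nakijiquinone M (28) joins a bicyclic sesquiterpene to a 2-hydroxy-5-(3-methylbutylamino)-1,4-benzoquinone through one methylene carbon, C11, which sits on the quaternary carbon C9 of the decalin. Ring A (C1–C5, C10) carries the gem-dimethyl carbon C4, and ring B (C5–C10) carries the C5=C6 olefin, so the quaternary C4 is bonded directly to the olefinic carbon C5. Three contiguous stereocentres lie along one edge of ring B: C8 (CH3), C9 (CH3 and C11) and C10 (H). The two methyl groups are cis, and the C10 hydrogen is trans to the C9 methyl, on the face of C11. The fragile parts are the aminohydroxyquinone (a vinylogous acid and amide, sensitive to base, nucleophiles and reductants) and the C5=C6 olefin, whose protonation would put a cation at C5 next to C4 and invite methyl migration or drift of the double bond to C5=C10. The real difficulty is to make the C4–C5 bond between a fully substituted carbon and a ring carbon that must end up sp2, with the C8/C9/C10 triad already in place, and then to attach an electron-rich arene to the neopentyl carbon C11. The key step uses two features: C4 is tertiary and gives a stable cation once its chloride is ionised, and C5 is the alpha carbon of a C6 carbonyl in ring B, so a C5=C6 enol ether can capture that cation and close ring A. C9, C11 and ring B correspond to the angular carbon, the saturated carbonyl carbon and the enone ring of 1 after its C1–C2 bond is cut.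

## Logic of the disconnections

28 is cut at the quinone C–N bond into 26 and 27. The carbon that bears nitrogen is a vinylogous ester carbon in 26, so the amine can be introduced last by addition–elimination and the basic nitrogen is kept out of all earlier steps. The forward step needs the amine to attack only the methoxy-bearing carbon next to the ring CH; the deprotonated hydroxyl of 26 shields the other side.

26 is traced through 25 to 24 by cutting one O–CH3 bond and returning the two quinone carbonyls to aryl methyl ethers. A tetramethoxyarene is inert to the organometallic and radical steps that attach it. The forward steps need an oxidation that spares the C5=C6 olefin and a hydrolysis that picks the methoxy group next to the C11-bearing carbon.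

24 is cut at the C11–aryl bond into 18 and 19, by way of 23. C11 is neopentyl and cannot be displaced, but as an aldehyde carbon it accepts an aryllithium. The cut is convergent and removes the whole arene. The price is a benzylic oxygen that must be removed by a radical path, because a cation at C11 next to quaternary C9 would rearrange.

18 is traced through 17 and 16 to 15 and 14 by adjusting the oxidation state of C11 and by re-forming a C6–O bond and a C5–H bond. The C6 carbonyl is what the ring closure leaves behind. An enol derivative toward C5 is disfavoured by allylic strain against the C4 methyl groups, so the olefin must come from anti elimination of an axial C6 leaving group. The forward step needs the C5 hydrogen to be lost in preference to the C7 hydrogen.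

14 is cut at the C4–C5 bond to give 12. This is the only bond that joins the quaternary C4 to ring B, and only an SN1 process can make it. The cut removes ring A and leaves a monocyclic ring B with a simple side chain. The forward step needs a regiodefined C5=C6 enol ether and a tertiary chloride in the same molecule, capture of the cation ahead of proton loss, and equilibration of the first-formed 13 to 14.

12 is traced to 11 by cutting the C10–H and O–Si bonds, and 11 to 10 by cutting the C4–Cl bond. Conjugate hydrosilylation of the enone gives the enol ether with fixed regiochemistry and sets C10 in one operation. The chloride must be installed first, because HCl would destroy the enol ether. The forward step needs hydride delivery to the alpha face of C10 without touching the C–Cl bond.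

10 is cut at the C8–CH3 bond to give 9, and 9 is traced through 8, 7 and 6 to 5 by changes of oxidation state at C6, C7/C8 and C11. Conjugate addition to a cross-conjugated dienone places the methyl group on the only unsubstituted beta carbon. C11 is reduced and silylated before the dienone is made, because a carboxyl group on the quaternary carbon of a cyclohexadienone would be lost by aromatisation. The forward step needs attack on the face opposite the silyloxymethyl group.

5 is cut at the C3=C4 double bond to give 4, and 4 is traced through 3 and 2 to 1 by re-forming the ring bond between the saturated carbonyl carbon of 1 and its alpha carbon. Ozonolysis of an enol ether leaves the two termini at different oxidation states (ester at C11, aldehyde at C3). The enone ring and the quaternary stereocentre of 1 are used unchanged. The forward step needs an enol ether at the saturated carbonyl only, which is reached through ketal 2 because the conjugated carbonyl does not ketalise under mild conditions.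

## Other disconnections considered

Alternative 1: The cut removes both C4–CH3 bonds. The 4,4-dimethyl-5-ene unit is traced to ketone A1, which still has a C3 carbonyl, and A1 to the conjugated C3-keto-4-ene A2, whose ring A would be unmasked from a methoxy-substituted benzene ring by Birch reduction and hydrolysis. In the forward step a hindered potassium alkoxide and excess methylating agent would convert A2, through its extended dienolate, into A1; the second methylation fixes the double bond at C5=C6.
- In favour: the chemistry is classical and non-cationic, and the olefin position follows directly from the alkylation. On this point it is better than the chosen plan, whose C5=C6 bond comes from an elimination (step 13) that must choose between two hydrogens.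
- Against: A2 must already contain the C8/C9/C10 triad, and the aromatic precursor offers no chiral-pool match comparable to 1, so absolute and relative configuration would need separate asymmetric steps. The dialkylation can stop at the monomethyl stage or go to O-alkylation. The C3 carbonyl, now next to the new quaternary C4, must then be removed (thioacetal desulfurisation or Wolff–Kishner reduction) without touching the olefin.
- Comparison: both plans carry one surplus carbonyl that must be deleted (C3 there, C6 here), so they are equal on that count. Alternative 1 is mechanistically safer for the gem-dimethyl/olefin unit. The chosen plan is stronger on the origin of C9 and on the control of C8 and C10. The step count would be similar at best.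

Alternative 2: The cut is made inside the quinone. Hydroquinone A3 is traced to the 4-hydroxycyclobutenone A4, which would be assembled on diisopropyl squarate A5 by two organometallic additions (a C11 carbon nucleophile, then the two-carbon ethoxyvinyl unit). In the forward step, thermolysis of A4 would open the four-membered ring to a dienylketene, six-electron electrocyclisation would close the six-membered ring, and tautomerisation would give A3. Oxidation, exchange of the ethoxy group for 27 and cleavage of the isopropyl ether would finish the quinone.
- In favour: all four oxygen positions differ from the start, so neither oxidation of a tetramethoxyarene nor a regioselective hydrolysis is needed. On regiocontrol of the quinone substituents it is better than steps 18 and 19 of the chosen plan.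
- Against: C11 must serve as a carbanion, which means a neopentyl halide and halogen–lithium exchange next to quaternary C9. About seven operations follow the decalin, against five in the chosen plan. The thermolysis exposes the C5=C6 olefin and an acid-sensitive enol ether to heat. The decalin itself is not addressed and would still have to be made, for example as 17.
- Comparison: on ring A and the decalin stereocentres the two are equal, because Alternative 2 takes them as they come. Its pericyclic key step is predictable. Its step economy is worse. It is a complement to the chosen decalin synthesis and not a competitor.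

Alternative 3: Ring B is cut at C7–C8 and C9–C10 into diene A6 (C7=C6–C5=C10) and dienophile A7. Their cycloadduct is aldehyde A8, which is the same compound as 18. In the forward step a chiral boron Lewis acid would bind the formyl group of A7 and direct a [4+2] cycloaddition with the formyl group exo.
- In favour: it would reach in one step what the chosen plan reaches only at step 15, so on step economy it is clearly better. The cis relation of the C8 and C9 methyl groups follows from the E geometry of A7, and the C5=C6 olefin is formed in place with no regiochemical question; on both points it is also better.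
- Against: both partners are poor. A7 is a beta-substituted, alpha-branched enal, and the inner diene carbon C5 of A6 is flanked by quaternary C4. The single step must deliver the correct regiochemistry (C10 to C9), the exo mode that puts the C10 hydrogen on the face of C11, and the absolute configuration, all with a catalyst class not established for this pairing. Diene polymerisation under Lewis acid is a further hazard.
- Comparison: the chosen plan is much longer, but it takes C9 from the chiral pool and sets C8 and C10 by separate substrate-controlled steps that can each be corrected. Alternative 3 concentrates all stereochemical and reactivity risk in one untested cycloaddition.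

Key step: step 11

Remarks on the chemistry (assumptions):
- Atoms are numbered as in the target decalin (C1–C10, C11 on C9). Beta is the face of the C9 methyl group and alpha is the face of C11. TBDPS is tert-butyldiphenylsilyl.
- The carbinol carbon C6 in 6 and 7, and C11 in 21, 22 and 23, are epimer mixtures. These centres are removed later, so the SMILES leave them open.
- The ring closure makes C5 a stereocentre for a time. The tether can deliver C4 only to the face of C5 on which the chain sits, so the first-formed ketone should be cis-fused (13). The trans-fused ketone 14 is reached by epimerisation, which is built into step 11.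
- The precursor 12 differs from the simplest design in three ways. The C11 ether is TBDPS, which should survive HCl and TiCl4 and enlarges the C9 substituent that steers the cuprate. The enol ether is dimethylphenylsilyl, the direct product of a conjugate hydrosilylation that leaves the C–Cl bond alone. The cyclisation is run with a hindered pyridine to protect the enol ether from HCl.

Step 1
Reactants: 1 (R)-Wieland–Miescher ketone
Product: 2 dimethyl ketal at the saturated carbonyl of 1
Conditions: HC(OMe)3, p-TsOH·H2O (cat.), MeOH, 0 °C → rt
Reagents that add atoms: trimethyl orthoformate, COC(OC)OC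
Why: Acid-catalysed ketalisation; the saturated carbonyl reacts while the conjugated carbonyl, which would have to give up its conjugation, is left alone, and the orthoformate removes water.

Step 2
Reactants: 2 dimethyl ketal
Product: 3 methyl enol ether (C=C between the former carbonyl carbon and its CH2 neighbour)
Conditions: TMSOTf (1.1 equiv), i-Pr2NEt, CH2Cl2, −30 → 0 °C; aq. NaHCO3
Reagents that add atoms: none
Why: Ketal-to-enol-ether elimination: TMSOTf ionises the ketal to an oxocarbenium ion and the amine removes a proton from the only alpha CH2 (the other neighbour is quaternary), so the enol ether is regiospecific; any silylation at the enone oxygen is undone by the bicarbonate work-up.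

Step 3
Reactants: 3 methyl enol ether
Product: 4 aldehyde ester: methyl (1R)-1-methyl-4-oxo-2-(3-oxopropyl)cyclohex-2-ene-1-carboxylate
Conditions: O3, CH2Cl2/MeOH 4:1, NaHCO3, −78 °C; then Me2S, −78 °C → rt
Reagents that add atoms: ozone, [O-][O+]=O
Why: Ozonolysis of an enol ether; the electron-rich enol ether reacts far faster than the electron-poor enone C=C, the oxygen-bearing carbon becomes the methyl ester (C11) and the other carbon the aldehyde (C3), so the termini are differentiated in one step.

Step 4
Reactants: 4 aldehyde ester
Product: 5 alkenyl ester: methyl (1R)-1-methyl-2-(4-methylpent-3-en-1-yl)-4-oxocyclohex-2-ene-1-carboxylate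
Conditions: i-PrPPh3I, n-BuLi, THF, 0 °C; then 4, −78 → 0 °C
Reagents that add atoms: isopropyltriphenylphosphonium iodide, CC(C)[P+](c1ccccc1)(c1ccccc1)c1ccccc1.[I-]
Why: Wittig olefination; the non-stabilised ylide reacts with the aldehyde at low temperature much faster than with the conjugated ketone or the ester on the quaternary carbon, giving the C3=C4 trisubstituted olefin.

Step 5
Reactants: 5 alkenyl ester
Product: 6 diol: (4R)-4-(hydroxymethyl)-4-methyl-3-(4-methylpent-3-en-1-yl)cyclohex-2-en-1-ol (both carbinol epimers)
Conditions: i-Bu2AlH (5 equiv), CH2Cl2, −78 → 0 °C; aq. KNaC4H4O6 (tartrate)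
Reagents that add atoms: none
Why: Hydride reduction of the hindered ester to the C11 alcohol with 1,2-reduction of the enone, which cannot be spared and is re-oxidised in step 7; the isolated olefin is inert.

Step 6
Reactants: 6 diol
Product: 7 primary TBDPS ether of 6 (allylic alcohol free)
Conditions: TBDPSCl (1.05 equiv), imidazole, CH2Cl2, 0 °C
Reagents that add atoms: tert-butyl(chloro)diphenylsilane, CC(C)(C)[Si](Cl)(c1ccccc1)c1ccccc1
Why: Silylation of an alcohol; the bulky silyl chloride should select the primary hydroxyl over the secondary ring carbinol.

Step 7
Reactants: 7 silyl ether allylic alcohol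
Product: 9 cross-conjugated dienone: (4R)-4-[(TBDPS-oxy)methyl]-4-methyl-3-(4-methylpent-3-en-1-yl)cyclohexa-2,5-dien-1-one, via enone 8 (not isolated)
Conditions: IBX (4 equiv), DMSO, rt, then 80 °C
Reagents that add atoms: none
Why: IBX oxidises the allylic alcohol to enone 8 at room temperature and, on heating, dehydrogenates the only alpha CH2–CH2 unit (C7–C8) through the enol, which is the known IBX dehydrogenation of ketones to enones and dienones.

Step 8
Reactants: 9 dienone
Product: 10 enone with 8β-methyl: (4R,5S)-4-[(TBDPS-oxy)methyl]-4,5-dimethyl-3-(4-methylpent-3-en-1-yl)cyclohex-2-en-1-one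
Conditions: Me2CuLi (from CuI and MeLi), Et2O, −78 → −20 °C; aq. NH4Cl
Reagents that add atoms: lithium dimethylcuprate, [Li+].C[Cu-]C (prepared from methyllithium, [Li]C, and CuI)
Why: Cuprate conjugate addition; C8 is the only unsubstituted beta carbon (C10 is fully substituted), and on the flat dienone the two C9 substituents point to opposite faces, so the methyl group should enter anti to the large CH2OTBDPS group, cis to the C9 methyl.

Step 9
Reactants: 10 enone with olefinic side chain
Product: 11 tertiary chloride: (4R,5S)-3-(4-chloro-4-methylpentyl)-4-[(TBDPS-oxy)methyl]-4,5-dimethylcyclohex-2-en-1-one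
Conditions: HCl (g), CH2Cl2, −40 → 0 °C
Reagents that add atoms: hydrogen chloride, Cl
Why: Markovnikov hydrochlorination of the trisubstituted olefin through the tertiary C4 cation; the enone is only reversibly protonated and the TBDPS ether should tolerate anhydrous HCl at low temperature.

Step 10
Reactants: 11 enone tertiary chloride
Product: 12 ring B dimethylphenylsilyl enol ether (C5=C6–OSiMe2Ph) with 10α-H and the 4-chloro-4-methylpentyl chain on C10
Conditions: [(Ph3P)CuH]6 (5 mol % Cu), PhMe2SiH (1.5 equiv), toluene, rt
Reagents that add atoms: dimethyl(phenyl)silane, C[SiH](C)c1ccccc1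
Why: Copper-hydride-catalysed 1,4-hydrosilylation of an enone gives the C5=C6 silyl enol ether regiospecifically and leaves the tertiary C–Cl bond alone; in the reactive half-chair (C8 methyl equatorial, C9 methyl axial) hydride reaches C10 axially from the alpha face, anti to the C9 methyl and trans to the C8 methyl as in the usual trans-3,5 outcome of cyclohexenone conjugate additions.

Step 11
Reactants: 12 silyl enol ether with tertiary chloride side chain
Product: 14 trans-fused 4,4-dimethyl C6 decalone (5β-H 10α-H) with 9α-CH2OTBDPS, via cis-fused ketone 13 (not isolated)
Conditions: TiCl4 (1.1 equiv), 2,6-di-tert-butyl-4-methylpyridine (0.3 equiv), CH2Cl2, −78 → −40 °C; aq. NaHCO3; then NaOMe (cat.), MeOH, rt → 40 °C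
Reagents that add atoms: none
Why: TiCl4 abstracts chloride from C4, C5 of the enol ether captures the tertiary cation, and the silyloxocarbenium ion loses PhMe2SiCl to return the C6 ketone. The closest known reaction type is the Lewis-acid-mediated alpha-tert-alkylation of silyl enol ethers with tertiary alkyl halides, an SN1 counterpart of enolate alkylation, used here intramolecularly. Ring A closes in a six-membered enol-exo mode [6-(enolexo)-exo]: C10, C1, C2, C3, C4 and C5 form the new ring and the enol C5=C6 bond lies outside it. The new stereocentre is C5: C4 must approach perpendicular to the enol ether plane and can do so only on the beta face that carries the C10 chain, so tether control should give cis-fused 13 first. C5 is alpha to the ketone, and 13 suffers either a syn-axial contact of C4 with the C9 methyl or an axial C1 opposite the C8 methyl, so methoxide equilibration should drain it into trans-fused 14; C8, C9 and C10 are untouched. Site selectivity for C5 comes from the regiodefined enol ether, and attack through C7 or through oxygen would require an eight-membered ring. Substitution has to beat proton loss from the cation and protodesilylation; low temperature, reversible ionisation and the hindered pyridine, which removes adventitious HCl without binding TiCl4, serve that purpose.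

Step 12
Reactants: 14 trans-fused decalone
Product: 15 axial 6α-alcohol of 14
Conditions: LiBH(s-Bu)3, THF, −78 → 0 °C; H2O
Reagents that add atoms: none
Why: Hindered borohydride reduction; the axial alpha trajectory to C6 is blocked by the syn-axial 4α-methyl group, so hydride should come along the equatorial path from the beta side and give the axial alcohol, whose C–O bond is antiperiplanar to the axial C5–H.

Step 13
Reactants: 15 axial alcohol
Product: 16 C5=C6 olefin: 4,4,8β,9β-tetramethyl-9α-(TBDPS-oxymethyl)-10α-H-octal-5-ene
Conditions: SOCl2, pyridine, −10 → 0 °C
Reagents that add atoms: none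
Why: Chlorosulfite formation and pyridine-induced anti (E2) elimination from the axial position; loss of the tertiary axial C5–H gives the more substituted olefin (Zaitsev orientation) and relieves the syn-axial 4α-CH3/6α-O contact, and the basic medium avoids a C6 cation and the hydride or methyl shifts it would trigger.

Step 14
Reactants: 16 silyl ether olefin
Product: 17 C11 alcohol (9α-hydroxymethyl octalin)
Conditions: Bu4NF, THF, 50 °C
Reagents that add atoms: none
Why: Fluoride cleavage of the silyl ether; the neopentyl position needs gentle warming and the olefin is inert.

Step 15
Reactants: 17 C11 alcohol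
Product: 18 C11 aldehyde
Conditions: 1,1,1-triacetoxy-1,1-dihydro-1,2-benziodoxol-3(1H)-one (DMP), NaHCO3, CH2Cl2, rt
Reagents that add atoms: none
Why: Periodinane oxidation of a primary alcohol under buffered, non-acidic conditions; the aldehyde has no alpha hydrogen and cannot epimerise or enolise.

Step 16
Reactants: 18 C11 aldehyde; 19 1,2,4,5-tetramethoxybenzene
Product: 23 S-methyl xanthate of the C11 benzylic alcohol (C11 epimers), via aryllithium 20 (not isolated), via lithium alkoxide 21 (not isolated), via lithium xanthate 22 (not isolated)
Conditions: 19, n-BuLi, THF, 0 °C → rt; add 18, −78 → 0 °C; CS2, rt; MeI, rt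
Reagents that add atoms: carbon disulfide, S=C=S; iodomethane, CI
Why: Directed ortho-lithiation between two methoxy groups gives 20, which adds to the unenolisable neopentyl aldehyde; the alkoxide 21 is trapped in the same flask with CS2 and MeI, the usual xanthate preparation for a Barton–McCombie deoxygenation.

Step 17
Reactants: 23 xanthate
Product: 24 9α-(2,3,5,6-tetramethoxybenzyl) octalin
Conditions: Bu3SnH, AIBN (cat.), toluene, 110 °C
Reagents that add atoms: none
Why: Barton–McCombie deoxygenation through a benzylic C11 radical; the radical cannot rearrange as a cation would, and cyclisation onto C5=C6 would need a four-ring or 5-endo closure.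

Step 18
Reactants: 24 tetramethoxyarene
Product: 25 2,5-dimethoxy-3-(decalinylmethyl)-1,4-benzoquinone
Conditions: (NH4)2Ce(NO3)6 (2.5 equiv), MeCN/H2O, 0 °C
Reagents that add atoms: water, O
Why: Oxidative demethylation of a para-dimethoxyarene to the quinone; both para pairs give the same product, and the short cold exposure should spare the hindered trisubstituted olefin.

Step 19
Reactants: 25 dimethoxyquinone
Product: 26 2-hydroxy-5-methoxy-3-(decalinylmethyl)-1,4-benzoquinone
Conditions: KOH, MeOH/H2O, rt; then aq. HCl to pH 3
Reagents that add atoms: potassium hydroxide, [K+].[OH-]
Why: Addition–elimination of hydroxide at a vinylogous ester carbon; the methoxy group flanked by the alkyl substituent is twisted out of conjugation and should be the one replaced, and the resulting vinylogous carboxylate stops a second hydrolysis.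

Step 20
Reactants: 26 hydroxy methoxy quinone; 27 3-methylbutan-1-amine
Product: 28 nakijiquinone M
Conditions: 27 (excess), NaHCO3, EtOH, rt; mild acidic work-up
Reagents that add atoms: none
Why: Addition–elimination of the primary amine at the remaining vinylogous ester carbon next to the ring CH; the ionised hydroxyl deactivates the other enone arm, so only the methoxy group is exchanged and no stereocentre is touched.

## Compound list

1 | (R)-Wieland–Miescher ketone, (8aR)-8a-methyl-3,4,8,8a-tetrahydronaphthalene-1,6(2H,7H)-dione | C[C@@]12CCC(=O)C=C1CCCC2=O | starting material
2 | (4aR)-5,5-dimethoxy-4a-methyl-4,4a,5,6,7,8-hexahydronaphthalen-2(3H)-one | C[C@@]12CCC(=O)C=C1CCCC2(OC)OC | intermediate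
3 | (4aR)-5-methoxy-4a-methyl-4,4a,7,8-tetrahydronaphthalen-2(3H)-one | C[C@@]12CCC(=O)C=C1CCC=C2OC | intermediate
4 | methyl (1R)-1-methyl-4-oxo-2-(3-oxopropyl)cyclohex-2-ene-1-carboxylate | C[C@@]1(C(=O)OC)CCC(=O)C=C1CCC=O | intermediate
5 | methyl (1R)-1-methyl-2-(4-methylpent-3-en-1-yl)-4-oxocyclohex-2-ene-1-carboxylate | C[C@@]1(C(=O)OC)CCC(=O)C=C1CCC=C(C)C | intermediate
6 | (4R)-4-(hydroxymethyl)-4-methyl-3-(4-methylpent-3-en-1-yl)cyclohex-2-en-1-ol, carbinol epimers | C[C@@]1(CO)CCC(O)C=C1CCC=C(C)C | intermediate
7 | (4R)-4-[(tert-butyldiphenylsilyloxy)methyl]-4-methyl-3-(4-methylpent-3-en-1-yl)cyclohex-2-en-1-ol, carbinol epimers | CC(C)(C)[Si](c1ccccc1)(c1ccccc1)OC[C@]1(C)CCC(O)C=C1CCC=C(C)C | intermediate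
8 | (4R)-4-[(tert-butyldiphenylsilyloxy)methyl]-4-methyl-3-(4-methylpent-3-en-1-yl)cyclohex-2-en-1-one | CC(C)(C)[Si](c1ccccc1)(c1ccccc1)OC[C@]1(C)CCC(=O)C=C1CCC=C(C)C | intermediate (not isolated)
9 | (4R)-4-[(tert-butyldiphenylsilyloxy)methyl]-4-methyl-3-(4-methylpent-3-en-1-yl)cyclohexa-2,5-dien-1-one | CC(C)(C)[Si](c1ccccc1)(c1ccccc1)OC[C@]1(C)C=CC(=O)C=C1CCC=C(C)C | intermediate
10 | (4R,5S)-4-[(tert-butyldiphenylsilyloxy)methyl]-4,5-dimethyl-3-(4-methylpent-3-en-1-yl)cyclohex-2-en-1-one (8β,9β-dimethyl) | CC(C)(C)[Si](c1ccccc1)(c1ccccc1)OC[C@@]1(C)C(CCC=C(C)C)=CC(=O)C[C@@H]1C | intermediate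
11 | (4R,5S)-3-(4-chloro-4-methylpentyl)-4-[(tert-butyldiphenylsilyloxy)methyl]-4,5-dimethylcyclohex-2-en-1-one | CC(C)(C)[Si](c1ccccc1)(c1ccccc1)OC[C@@]1(C)C(CCCC(C)(C)Cl)=CC(=O)C[C@@H]1C | intermediate
12 | ring B C5=C6 dimethylphenylsilyl enol ether with 10α-H, 8β-CH3, 9β-CH3, 9α-CH2OTBDPS and the 4-chloro-4-methylpentyl chain on C10 | CC(C)(C)[Si](c1ccccc1)(c1ccccc1)OC[C@@]1(C)[C@H](CCCC(C)(C)Cl)C=C(O[Si](C)(C)c2ccccc2)C[C@@H]1C | intermediate
13 | cis-fused (5α-H,10α-H) 4,4,8β,9β-tetramethyl-9α-(TBDPS-oxymethyl)decalin-6-one | CC(C)(C)[Si](c1ccccc1)(c1ccccc1)OC[C@@]1(C)[C@@H]2CCCC(C)(C)[C@@H]2C(=O)C[C@@H]1C | intermediate (not isolated)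
14 | trans-fused (5β-H,10α-H) 4,4,8β,9β-tetramethyl-9α-(TBDPS-oxymethyl)decalin-6-one | CC(C)(C)[Si](c1ccccc1)(c1ccccc1)OC[C@@]1(C)[C@@H]2CCCC(C)(C)[C@H]2C(=O)C[C@@H]1C | intermediate
15 | 6α-hydroxy (axial) trans-decalin derived from 14 | CC(C)(C)[Si](c1ccccc1)(c1ccccc1)OC[C@@]1(C)[C@@H]2CCCC(C)(C)[C@H]2[C@@H](O)C[C@@H]1C | intermediate
16 | 4,4,8β,9β-tetramethyl-9α-(TBDPS-oxymethyl)-10α-H-octal-5-ene | CC(C)(C)[Si](c1ccccc1)(c1ccccc1)OC[C@@]1(C)[C@@H]2CCCC(C)(C)C2=CC[C@@H]1C | intermediate
17 | 9α-(hydroxymethyl)-4,4,8β,9β-tetramethyl-10α-H-octal-5-ene | OC[C@@]1(C)[C@@H]2CCCC(C)(C)C2=CC[C@@H]1C | intermediate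
18 | C11 aldehyde: 4,4,8β,9β-tetramethyl-10α-H-octal-5-ene-9α-carbaldehyde | O=C[C@@]1(C)[C@@H]2CCCC(C)(C)C2=CC[C@@H]1C | intermediate
19 | 1,2,4,5-tetramethoxybenzene | COc1cc(OC)c(OC)cc1OC | starting material
20 | 2,3,5,6-tetramethoxyphenyllithium | [Li]c1c(OC)c(OC)cc(OC)c1OC | intermediate (not isolated)
21 | lithium alkoxide of the C11 (2,3,5,6-tetramethoxyphenyl)carbinol, C11 epimers | [Li]OC(c1c(OC)c(OC)cc(OC)c1OC)[C@@]1(C)[C@@H]2CCCC(C)(C)C2=CC[C@@H]1C | intermediate (not isolated)
22 | lithium O-alkyl dithiocarbonate of the C11 carbinol, C11 epimers | [Li+].[S-]C(=S)OC(c1c(OC)c(OC)cc(OC)c1OC)[C@@]1(C)[C@@H]2CCCC(C)(C)C2=CC[C@@H]1C | intermediate (not isolated)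
23 | O-alkyl S-methyl dithiocarbonate (xanthate) of the C11 carbinol, C11 epimers | CSC(=S)OC(c1c(OC)c(OC)cc(OC)c1OC)[C@@]1(C)[C@@H]2CCCC(C)(C)C2=CC[C@@H]1C | intermediate
24 | 9α-(2,3,5,6-tetramethoxybenzyl)-4,4,8β,9β-tetramethyl-10α-H-octal-5-ene | COc1cc(OC)c(OC)c(C[C@@]2(C)[C@@H]3CCCC(C)(C)C3=CC[C@@H]2C)c1OC | intermediate
25 | 2,5-dimethoxy-3-(decalinylmethyl)-1,4-benzoquinone | COC1=CC(=O)C(OC)=C(C[C@@]2(C)[C@@H]3CCCC(C)(C)C3=CC[C@@H]2C)C1=O | intermediate
26 | 2-hydroxy-5-methoxy-3-(decalinylmethyl)-1,4-benzoquinone | COC1=CC(=O)C(O)=C(C[C@@]2(C)[C@@H]3CCCC(C)(C)C3=CC[C@@H]2C)C1=O | intermediate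
27 | 3-methylbutan-1-amine | CC(C)CCN | starting material
28 | nakijiquinone M | CC(C)CCNC1=CC(=O)C(O)=C(C[C@@]2(C)[C@@H]3CCCC(C)(C)C3=CC[C@@H]2C)C1=O | target

## Step count and least certain steps

Total: 20 steps. Longest linear sequence: 20 steps (1 → 28); 19 and 27 are purchased and enter at steps 16 and 20.

**Step 11 (key step).** The cation may lose a proton, or the enol ether may be protodesilylated, before the C4–C5 bond forms. The closure must bring a tertiary centre onto the face of C5 that also carries the axial C9 methyl, or else pass through a twisted ring B. The fallback closes the same bond under equilibrating protic conditions from the keto-olefin. Enone 10 is reduced under the conditions of step 10 to the dimethylphenylsilyl enol ether F1, K2CO3 in MeOH releases the saturated ketone F2, and F2 is cyclised with a Lewis-acid-assisted proton source (SnCl4 with a phenol, CH2Cl2, −78 → −20 °C). The olefin is protonated reversibly and the ketone enol acts as terminator. Methoxide equilibration then returns the route at 14.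

**Step 8.** Facial discrimination on the flat dienone may be poor, because CH3 and CH2OTBDPS differ mainly by a group that can rotate away. The fallback replaces substrate control by catalyst control: copper-catalysed asymmetric conjugate addition of Me2Zn to 9 with Cu(OTf)2 and a binaphthol-derived phosphoramidite ligand, with the ligand enantiomer chosen to deliver the methyl group to the beta face. It leads directly from 9 to 10; no new compound is made (F0).

**Step 10.** Hydride transfer to the fully substituted C10 next to quaternary C9 may be slow, or may occur on the beta face if the conformer with an axial silyloxymethyl group reacts. The fallback uses a different catalytic manifold. RhCl(PPh3)3 with Et3SiH (benzene, 60 °C) transfers silicon to oxygen first and hydrogen to C10 by reductive elimination from an oxa-allyl rhodium hydride. This converts 11 into the triethylsilyl enol ether F3, which is cyclised under the conditions of step 11 and rejoins the route at 14.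

**Step 13.** Elimination may go toward C7, whose axial hydrogen is less crowded than the tertiary C5 hydrogen, or ionisation may lead to hydride and methyl shifts. The fallback leaves the alcohol route. Ketone 14 is condensed with p-toluenesulfonylhydrazide to the tosylhydrazone F4, and its sodium salt (NaH) is heated in toluene/diglyme at about 140 °C (aprotic Bamford–Stevens reaction). The C6 carbene should prefer 1,2-shift of the tertiary C5 hydrogen and give 16 directly.

**Step 19.** Hydroxide may attack the methoxy-bearing carbon next to the ring CH instead of the one next to the alkyl group, or the quinone may degrade in base. The fallback reverses the order. Quinone 25 is treated with 27 in EtOH; the amine should select the unhindered vinylogous ester carbon and give the 2-methoxy-5-(3-methylbutylamino)quinone F5. The remaining methoxy group is then hydrolysed with aqueous KOH in MeOH followed by acidification, and the route is rejoined at 28.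

## Further compounds

F1 | step 11 | C5=C6 dimethylphenylsilyl enol ether with the 4-methylpent-3-enyl chain on C10 (10α-H) | CC(C)(C)[Si](c1ccccc1)(c1ccccc1)OC[C@@]1(C)[C@H](CCC=C(C)C)C=C(O[Si](C)(C)c2ccccc2)C[C@@H]1C
F2 | step 11 | saturated ring B ketone with the 4-methylpent-3-enyl chain on C10 (10α-H, 8β-CH3, 9β-CH3, 9α-CH2OTBDPS) | CC(C)(C)[Si](c1ccccc1)(c1ccccc1)OC[C@@]1(C)[C@H](CCC=C(C)C)CC(=O)C[C@@H]1C
F0 | step 8 | none | none
F3 | step 10 | C5=C6 triethylsilyl enol ether analogue of 12 | CC(C)(C)[Si](c1ccccc1)(c1ccccc1)OC[C@@]1(C)[C@H](CCCC(C)(C)Cl)C=C(O[Si](CC)(CC)CC)C[C@@H]1C
F4 | step 13 | p-toluenesulfonylhydrazone of 14 | CC(C)(C)[Si](c1ccccc1)(c1ccccc1)OC[C@@]1(C)[C@@H]2CCCC(C)(C)[C@H]2C(=NNS(=O)(=O)c2ccc(C)cc2)C[C@@H]1C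
F5 | step 19 | 2-methoxy-5-(3-methylbutylamino)-3-(decalinylmethyl)-1,4-benzoquinone | CC(C)CCNC1=CC(=O)C(OC)=C(C[C@@]2(C)[C@@H]3CCCC(C)(C)C3=CC[C@@H]2C)C1=O
A1 | alternative 1 | 4,4-dimethyl C3-keto-5-ene with 9α-silyloxymethyl | CC(C)(C)[Si](C)(C)OC[C@@]1(C)[C@@H]2CCC(=O)C(C)(C)C2=CC[C@@H]1C
A2 | alternative 1 | C3-keto-4-ene with 9α-silyloxymethyl | CC(C)(C)[Si](C)(C)OC[C@@]1(C)[C@@H]2CCC(=O)C=C2CC[C@@H]1C
A3 | alternative 2 | 5-ethoxy-2-isopropoxy-3-(decalinylmethyl)hydroquinone | CCOc1cc(O)c(OC(C)C)c(C[C@@]2(C)[C@@H]3CCCC(C)(C)C3=CC[C@@H]2C)c1O
A4 | alternative 2 | 4-[(Z)-2-ethoxyvinyl]-4-hydroxy-3-isopropoxy-2-(decalinylmethyl)cyclobut-2-en-1-one | CCO/C=C\C1(O)C(OC(C)C)=C(C[C@@]2(C)[C@@H]3CCCC(C)(C)C3=CC[C@@H]2C)C1=O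
A5 | alternative 2 | diisopropyl squarate | CC(C)OC1=C(OC(C)C)C(=O)C1=O
A6 | alternative 3 | 6,6-dimethyl-1-vinylcyclohexene | C=CC1=CCCCC1(C)C
A7 | alternative 3 | (E)-2-methylbut-2-enal | C/C=C(\C)C=O
A8 | alternative 3 | decalin C11 aldehyde (identical with 18) | O=C[C@@]1(C)[C@@H]2CCCC(C)(C)C2=CC[C@@H]1C
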